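**Retrosynthetic overview**
1. Feature: C1–C2–C3 with the peroxide oxygen on C3 is a β-oxygenated acid, the opened form of an oxetan-2-one whose ring C4 is target C3. The 1,2-dioxane (O–O, C3–C6) is therefore closed last: the C6 hydroperoxide displaces the lactone oxygen at C3 with inversion, and that oxygen stays on C1 as the acid.
2. The oxetan-2-one is cut to ketene (from acetyl chloride) and a C3 aldehyde that carries the (6S)-peroxide as a 2-methoxyprop-2-yl peroxyketal; this forms C2–C3 and O–C1.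
3. The C6–OO bond comes from SN2 inversion of a (6R)-triflate; the (17Z,19E)-diene from a Wittig reaction of a C17 ylide with (E)-hepta-2,6-dienal, placed before the peroxide because of PPh3.
4. The trans-oxolane (O, C7–C10) comes from Shi epoxidation of an (E)-C6=C7 alkenol and 5-exo opening at C7 by the C10 hydroxyl; the alkene from a Julia–Kocienski reaction; C10 from (S)-1,2-epoxy-5-hexene.
5. Ring order: oxolane (step 8), oxetan-2-one (step 17), 1,2-dioxane (step 19).

Key step: step 17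

Assumption: O-trimethylsilylquinidine is taken as the pseudoenantiomer that gives the (R)-4-alkyl oxetan-2-one from an unbranched aldehyde; if the sense is the reverse, O-trimethylsilylquinine is used under the same conditions.

**Step 1**
Reactants: 1 (S)-2-(but-3-en-1-yl)oxirane [(S)-1,2-epoxy-5-hexene]; 2 1-bromo-6-chlorohexane
Product: 4 (5R)-12-chlorododec-1-en-5-ol, via 6-chlorohexylmagnesium bromide 3 (not isolated)
Conditions: 2, Mg, THF, 25 °C; then CuI (10 mol %), 1, THF, −30 → 0 °C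
Reagents that add atoms: none
Why: Copper-catalysed SN2 opening of the terminal epoxide at its CH2 (C11) by the Grignard reagent formed selectively at the C–Br bond; the epoxide stereocentre is untouched and becomes C10 (R, the descriptor changing only through the priority switch).

**Step 2**
Reactants: 4 (5R)-12-chlorododec-1-en-5-ol
Product: 5 {[(5R)-12-chlorododec-1-en-5-yl]oxy}triethylsilane
Conditions: Et3SiCl, imidazole, CH2Cl2, 0 °C → rt
Reagents that add atoms: triethylsilyl chloride, CC[Si](Cl)(CC)CC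
Why: Standard silylation of a secondary alcohol, needed so that the aldehyde of step 3 does not close to a lactol.

**Step 3**
Reactants: 5 {[(5R)-12-chlorododec-1-en-5-yl]oxy}triethylsilane
Product: 6 (4R)-11-chloro-4-(triethylsilyloxy)undecanal
Conditions: O3, CH2Cl2, −78 °C; then PPh3, −78 °C → rt
Reagents that add atoms: ozone, [O-][O+]=O
Why: Ozonolysis with reductive work-up cleaves the only alkene to the C7 aldehyde; silyl ether and primary chloride are inert.

**Step 4**
Reactants: 7 butane-1,4-diol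
Product: 8 4-{[tert-butyl(diphenyl)silyl]oxy}butan-1-ol
Conditions: t-BuPh2SiCl (limiting), 7 (excess), imidazole, DMF, 0 °C → rt
Reagents that add atoms: tert-butyl(chloro)diphenylsilane, CC(C)(C)[Si](Cl)(c1ccccc1)c1ccccc1
Why: Statistical monosilylation of a symmetric diol used in excess; this unit becomes C3–C6.

**Step 5**
Reactants: 8 4-{[tert-butyl(diphenyl)silyl]oxy}butan-1-ol
Product: 9 5-[(4-{[tert-butyl(diphenyl)silyl]oxy}butyl)sulfanyl]-1-phenyl-1H-tetrazole
Conditions: 1-phenyl-1H-tetrazole-5-thiol, PPh3, diisopropyl azodicarboxylate, THF, 0 °C → rt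
Reagents that add atoms: 1-phenyl-1H-tetrazole-5-thiol, Sc1nnnn1-c1ccccc1
Why: Mitsunobu thioetherification of a primary alcohol with an acidic heteroaryl thiol.

**Step 6**
Reactants: 9 5-[(4-{[tert-butyl(diphenyl)silyl]oxy}butyl)sulfanyl]-1-phenyl-1H-tetrazole
Product: 10 5-[(4-{[tert-butyl(diphenyl)silyl]oxy}butyl)sulfonyl]-1-phenyl-1H-tetrazole
Conditions: 30 % aqueous H2O2, (NH4)6Mo7O24·4H2O (10 mol %), EtOH, 0 °C → rt
Reagents that add atoms: hydrogen peroxide, OO
Why: Molybdate-catalysed oxidation of the sulfide to the sulfone, the usual entry to Julia–Kocienski reagents.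

**Step 7**
Reactants: 6 (4R)-11-chloro-4-(triethylsilyloxy)undecanal; 10 5-[(4-{[tert-butyl(diphenyl)silyl]oxy}butyl)sulfonyl]-1-phenyl-1H-tetrazole
Product: 12 (4E,8R)-1-{[tert-butyl(diphenyl)silyl]oxy}-15-chloropentadec-4-en-8-ol, via bis-silyl E-alkene 11 (not isolated)
Conditions: 10, KN(SiMe3)2, DME, −60 °C; 6, −60 °C → rt; crude product, pyridinium p-toluenesulfonate, MeOH, rt
Reagents that add atoms: none
Why: Julia–Kocienski olefination of an unbranched aldehyde with a 1-phenyltetrazolyl sulfone under potassium/DME conditions should give the (E)-C6=C7 alkene, and mild acid methanolysis then removes only the triethylsilyl group.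

**Step 8**
Reactants: 12 (4E,8R)-1-{[tert-butyl(diphenyl)silyl]oxy}-15-chloropentadec-4-en-8-ol
Product: 14 (1R)-4-{[tert-butyl(diphenyl)silyl]oxy}-1-[(2S,5R)-5-(7-chloroheptyl)oxolan-2-yl]butan-1-ol, via hydroxy epoxide 13 (not isolated)
Conditions: 1,2:4,5-di-O-isopropylidene-β-D-erythro-2,3-hexodiulo-2,6-pyranose (D-fructose-derived Shi ketone, 30 mol %), KHSO5 (as 2KHSO5·KHSO4·K2SO4), K2CO3, Bu4NHSO4, MeCN/CH2(OMe)2/aqueous Na2B4O7–Na2EDTA buffer, 0 °C; crude product, camphorsulfonic acid (10 mol %), CH2Cl2, 0 °C → rt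
Reagents that add atoms: potassium peroxymonosulfate, [K+].[O-]S(=O)(=O)OO
Why: Shi epoxidation, in which the chiral dioxirane delivers oxygen to one face of the trans-alkene to give the (6R,7R)-epoxide under reagent control, followed by acid-catalysed 5-exo-tet opening by the C10 hydroxyl with inversion at C7, which sets C7 (S), leaves the C6 carbinol (R) and gives the 2,5-trans-oxolane.

**Step 9**
Reactants: 14 (1R)-4-{[tert-butyl(diphenyl)silyl]oxy}-1-[(2S,5R)-5-(7-chloroheptyl)oxolan-2-yl]butan-1-ol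
Product: 15 (7-{(2R,5S)-5-[(1R)-4-{[tert-butyl(diphenyl)silyl]oxy}-1-hydroxybutyl]oxolan-2-yl}heptyl)triphenylphosphonium iodide
Conditions: PPh3, NaI, MeCN, reflux
Reagents that add atoms: triphenylphosphine, c1ccc(cc1)P(c1ccccc1)c1ccccc1; sodium iodide, [Na+].[I-]
Why: In situ Finkelstein exchange of the primary chloride and quaternisation of PPh3 by the primary iodide; the secondary alcohol and the silyl ether do not react.

**Step 10**
Reactants: 16 pent-4-enal; 17 (triphenylphosphoranylidene)acetaldehyde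
Product: 18 (2E)-hepta-2,6-dienal
Conditions: toluene, 80 °C
Reagents that add atoms: none
Why: Wittig reaction with a stabilised formyl ylide, which is E-selective and gives the two-carbon homologated enal (C18–C24).

**Step 11**
Reactants: 15 (7-{(2R,5S)-5-[(1R)-4-{[tert-butyl(diphenyl)silyl]oxy}-1-hydroxybutyl]oxolan-2-yl}heptyl)triphenylphosphonium iodide; 18 (2E)-hepta-2,6-dienal
Product: 20 (1R)-4-{[tert-butyl(diphenyl)silyl]oxy}-1-{(2S,5R)-5-[(7Z,9E)-tetradeca-7,9,13-trien-1-yl]oxolan-2-yl}butan-1-ol, via alkoxide ylide 19 (not isolated)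
Conditions: NaN(SiMe3)2 (2.1 equiv), THF, −78 → 0 °C; then 18, −78 °C → rt
Reagents that add atoms: none
Why: Wittig reaction of a non-stabilised ylide with an enal under lithium-free conditions should form the new C17=C18 bond Z while the enal keeps its E bond; the second equivalent of base covers the free hydroxyl.

**Step 12**
Reactants: 20 (1R)-4-{[tert-butyl(diphenyl)silyl]oxy}-1-{(2S,5R)-5-[(7Z,9E)-tetradeca-7,9,13-trien-1-yl]oxolan-2-yl}butan-1-ol
Product: 21 (1R)-4-{[tert-butyl(diphenyl)silyl]oxy}-1-{(2S,5R)-5-[(7Z,9E)-tetradeca-7,9,13-trien-1-yl]oxolan-2-yl}butyl trifluoromethanesulfonate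
Conditions: (CF3SO2)2O, 2,6-lutidine, CH2Cl2, −78 → −40 °C; cold aqueous NaHCO3 work-up, used at once
Reagents that add atoms: trifluoromethanesulfonic anhydride, O=S(=O)(OS(=O)(=O)C(F)(F)F)C(F)(F)F
Why: O-Sulfonylation of the secondary carbinol with retention at C6; the hindered base and low temperature spare the alkenes.

**Step 13**
Reactants: 22 2,3-dimethylbut-2-ene
Product: 24 2-methoxyprop-2-yl hydroperoxide, via acetone O-oxide 23 (not isolated)
Conditions: O3, MeOH/CH2Cl2, −78 °C; N2 purge, cold concentration, no reductant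
Reagents that add atoms: ozone, [O-][O+]=O; methanol, CO
Why: Ozonolysis in methanol, in which the carbonyl oxide from cycloreversion of the primary ozonide is trapped by the solvent to give the α-methoxy hydroperoxide.

**Step 14**
Reactants: 21 (1R)-4-{[tert-butyl(diphenyl)silyl]oxy}-1-{(2S,5R)-5-[(7Z,9E)-tetradeca-7,9,13-trien-1-yl]oxolan-2-yl}butyl trifluoromethanesulfonate; 24 2-methoxyprop-2-yl hydroperoxide
Product: 25 tert-butyl{[(4S)-4-[(2-methoxypropan-2-yl)peroxy]-4-{(2S,5R)-5-[(7Z,9E)-tetradeca-7,9,13-trien-1-yl]oxolan-2-yl}butyl]oxy}diphenylsilane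
Conditions: 24 (3 equiv), KOt-Bu (2.5 equiv), THF, −20 → 0 °C
Reagents that add atoms: none
Why: Alkylation of a hydroperoxide anion by a secondary triflate (SN2) inverts C6 from R to S; the excess hydroperoxide consumes all tert-butoxide, so the nucleophile is the weakly basic peroxide anion.

**Step 15**
Reactants: 25 tert-butyl{[(4S)-4-[(2-methoxypropan-2-yl)peroxy]-4-{(2S,5R)-5-[(7Z,9E)-tetradeca-7,9,13-trien-1-yl]oxolan-2-yl}butyl]oxy}diphenylsilane
Product: 26 (4S)-4-[(2-methoxypropan-2-yl)peroxy]-4-{(2S,5R)-5-[(7Z,9E)-tetradeca-7,9,13-trien-1-yl]oxolan-2-yl}butan-1-ol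
Conditions: Bu4NF, THF, 0 °C
Reagents that add atoms: none
Why: Fluoride desilylation; the peroxyketal is stable to base and fluoride and labile only to acid.

**Step 16**
Reactants: 26 (4S)-4-[(2-methoxypropan-2-yl)peroxy]-4-{(2S,5R)-5-[(7Z,9E)-tetradeca-7,9,13-trien-1-yl]oxolan-2-yl}butan-1-ol
Product: 27 (4S)-4-[(2-methoxypropan-2-yl)peroxy]-4-{(2S,5R)-5-[(7Z,9E)-tetradeca-7,9,13-trien-1-yl]oxolan-2-yl}butanal
Conditions: Dess–Martin periodinane, pyridine, CH2Cl2, 0 °C → rt
Reagents that add atoms: none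
Why: Dess–Martin oxidation of the primary alcohol to the C3 aldehyde, buffered with pyridine so that the acetic acid released does not cleave the peroxyketal.

**Step 17**
Reactants: 27 (4S)-4-[(2-methoxypropan-2-yl)peroxy]-4-{(2S,5R)-5-[(7Z,9E)-tetradeca-7,9,13-trien-1-yl]oxolan-2-yl}butanal; 28 acetyl chloride
Product: 30 (4R)-4-[(3S)-3-[(2-methoxypropan-2-yl)peroxy]-3-{(2S,5R)-5-[(7Z,9E)-tetradeca-7,9,13-trien-1-yl]oxolan-2-yl}propyl]oxetan-2-one, via ketene 29 (not isolated)
Conditions: O-trimethylsilylquinidine (10 mol %), LiClO4 (1 equiv), i-Pr2NEt (2.5 equiv), CH2Cl2/Et2O, −78 °C; 28 added over 2 h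
Reagents that add atoms: none
Why: i-Pr2NEt dehydrohalogenates 28 to ketene 29, which the quinuclidine nitrogen of the alkaloid captures as a chiral acylammonium enolate; this adds through a lithium-organised closed transition state to the aldehyde carbon C3 of 27 (C2–C3 bond), and the aldolate then closes on the acylammonium carbonyl (O–C1 bond, 4-exo-trig) and releases the catalyst. The closest known reaction is the cinchona alkaloid/LiClO4 acyl halide–aldehyde cyclocondensation of unbranched aliphatic aldehydes, a formal ketene–aldehyde (2+2) cycloaddition. The one new stereocentre, C3 (R), is set by the catalyst, because C6, C7 and C10 are too remote to bias the aldehyde faces. The step needs enantiofacial selectivity and chemoselectivity for the aldehyde: the peroxyketal offers no acidic or electrophilic site under amine-buffered conditions at −78 °C, and unactivated ketene should not add to the diene or the terminal alkene at this temperature. Slow addition of 28 keeps the ketene concentration low and suppresses its dimerisation.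

**Step 18**
Reactants: 30 (4R)-4-[(3S)-3-[(2-methoxypropan-2-yl)peroxy]-3-{(2S,5R)-5-[(7Z,9E)-tetradeca-7,9,13-trien-1-yl]oxolan-2-yl}propyl]oxetan-2-one
Product: 31 (4R)-4-[(3S)-3-hydroperoxy-3-{(2S,5R)-5-[(7Z,9E)-tetradeca-7,9,13-trien-1-yl]oxolan-2-yl}propyl]oxetan-2-one
Conditions: AcOH/THF/H2O (4:2:1), 20 °C, short reaction time
Reagents that add atoms: none
Why: Mild acid hydrolysis of the mixed peroxyketal, which is far more labile than the 4-alkyl β-lactone, frees the C6 hydroperoxide without touching C3 or C6.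

**Step 19**
Reactants: 31 (4R)-4-[(3S)-3-hydroperoxy-3-{(2S,5R)-5-[(7Z,9E)-tetradeca-7,9,13-trien-1-yl]oxolan-2-yl}propyl]oxetan-2-one
Product: 32 2-[(3S,6S)-6-{(2S,5R)-5-[(7Z,9E)-tetradeca-7,9,13-trien-1-yl]oxolan-2-yl}-1,2-dioxan-3-yl]acetic acid
Conditions: Cs2CO3 (1.2 equiv), DMF (0.01 M), 0 °C → rt; then 0.5 M HCl to pH 3, 0 °C
Reagents that add atoms: none
Why: Proposed new method: the cesium hydroperoxide anion at C6 should attack C3 of the strained oxetan-2-one from the backside in a 6-exo-tet SN2 (alkyl–oxygen cleavage, carboxylate leaving group, roughly 23 kcal/mol of ring strain released), inverting C3 from R to S and giving the trans-3,6-disubstituted 1,2-dioxane directly as its carboxylate; attack at the carbonyl would need an eight-membered transition state, and high dilution should suppress intermolecular acylation and carboxylate-initiated oligomerisation; the closest known reactions are the SN2 opening of 4-alkyl β-lactones at C4 by azide, thiolate or sulfonamide anions and the intramolecular alkylation of hydroperoxides by sulfonates or oxetanes to give 1,2-dioxanes and 1,2-dioxolanes.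

**Compound list**
1 | (S)-2-(but-3-en-1-yl)oxirane | C=CCC[C@H]1CO1 | starting material
2 | 1-bromo-6-chlorohexane | ClCCCCCCBr | starting material
3 | 6-chlorohexylmagnesium bromide | ClCCCCCC[Mg]Br | intermediate
4 | (5R)-12-chlorododec-1-en-5-ol | C=CCC[C@H](O)CCCCCCCCl | intermediate
5 | {[(5R)-12-chlorododec-1-en-5-yl]oxy}triethylsilane | C=CCC[C@H](O[Si](CC)(CC)CC)CCCCCCCCl | intermediate
6 | (4R)-11-chloro-4-(triethylsilyloxy)undecanal | O=CCC[C@H](O[Si](CC)(CC)CC)CCCCCCCCl | intermediate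
7 | butane-1,4-diol | OCCCCO | starting material
8 | 4-{[tert-butyl(diphenyl)silyl]oxy}butan-1-ol | CC(C)(C)[Si](OCCCCO)(c1ccccc1)c1ccccc1 | intermediate
9 | 5-[(4-{[tert-butyl(diphenyl)silyl]oxy}butyl)sulfanyl]-1-phenyl-1H-tetrazole | CC(C)(C)[Si](OCCCCSc1nnnn1-c1ccccc1)(c1ccccc1)c1ccccc1 | intermediate
10 | 5-[(4-{[tert-butyl(diphenyl)silyl]oxy}butyl)sulfonyl]-1-phenyl-1H-tetrazole | CC(C)(C)[Si](OCCCCS(=O)(=O)c1nnnn1-c1ccccc1)(c1ccccc1)c1ccccc1 | intermediate
11 | tert-butyl{[(4E,8R)-15-chloro-8-(triethylsilyloxy)pentadec-4-en-1-yl]oxy}diphenylsilane | CC(C)(C)[Si](OCCC/C=C/CC[C@H](O[Si](CC)(CC)CC)CCCCCCCCl)(c1ccccc1)c1ccccc1 | intermediate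
12 | (4E,8R)-1-{[tert-butyl(diphenyl)silyl]oxy}-15-chloropentadec-4-en-8-ol | CC(C)(C)[Si](OCCC/C=C/CC[C@H](O)CCCCCCCCl)(c1ccccc1)c1ccccc1 | intermediate
13 | (3R)-1-[(2R,3R)-3-(3-{[tert-butyl(diphenyl)silyl]oxy}propyl)oxiran-2-yl]-10-chlorodecan-3-ol | CC(C)(C)[Si](OCCC[C@H]1O[C@@H]1CC[C@H](O)CCCCCCCCl)(c1ccccc1)c1ccccc1 | intermediate
14 | (1R)-4-{[tert-butyl(diphenyl)silyl]oxy}-1-[(2S,5R)-5-(7-chloroheptyl)oxolan-2-yl]butan-1-ol | CC(C)(C)[Si](OCCC[C@@H](O)[C@@H]1CC[C@@H](CCCCCCCCl)O1)(c1ccccc1)c1ccccc1 | intermediate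
15 | (7-{(2R,5S)-5-[(1R)-4-{[tert-butyl(diphenyl)silyl]oxy}-1-hydroxybutyl]oxolan-2-yl}heptyl)triphenylphosphonium iodide | CC(C)(C)[Si](OCCC[C@@H](O)[C@@H]1CC[C@@H](CCCCCCC[P+](c2ccccc2)(c2ccccc2)c2ccccc2)O1)(c1ccccc1)c1ccccc1.[I-] | intermediate
16 | pent-4-enal | C=CCCC=O | starting material
17 | (triphenylphosphoranylidene)acetaldehyde | O=CC=P(c1ccccc1)(c1ccccc1)c1ccccc1 | starting material
18 | (2E)-hepta-2,6-dienal | C=CCC/C=C/C=O | intermediate
19 | sodium alkoxide ylide formed from 15 | CC(C)(C)[Si](OCCC[C@@H]([O-])[C@@H]1CC[C@@H](CCCCCCC=P(c2ccccc2)(c2ccccc2)c2ccccc2)O1)(c1ccccc1)c1ccccc1.[Na+] | intermediate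
20 | (1R)-4-{[tert-butyl(diphenyl)silyl]oxy}-1-{(2S,5R)-5-[(7Z,9E)-tetradeca-7,9,13-trien-1-yl]oxolan-2-yl}butan-1-ol | C=CCC/C=C/C=C\CCCCCC[C@@H]1CC[C@@H]([C@H](O)CCCO[Si](c2ccccc2)(c2ccccc2)C(C)(C)C)O1 | intermediate
21 | (1R)-4-{[tert-butyl(diphenyl)silyl]oxy}-1-{(2S,5R)-5-[(7Z,9E)-tetradeca-7,9,13-trien-1-yl]oxolan-2-yl}butyl trifluoromethanesulfonate | C=CCC/C=C/C=C\CCCCCC[C@@H]1CC[C@@H]([C@H](OS(=O)(=O)C(F)(F)F)CCCO[Si](c2ccccc2)(c2ccccc2)C(C)(C)C)O1 | intermediate
22 | 2,3-dimethylbut-2-ene | CC(C)=C(C)C | starting material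
23 | acetone O-oxide | CC(C)=[O+][O-] | intermediate
24 | 2-methoxyprop-2-yl hydroperoxide | COC(C)(C)OO | intermediate
25 | tert-butyl{[(4S)-4-[(2-methoxypropan-2-yl)peroxy]-4-{(2S,5R)-5-[(7Z,9E)-tetradeca-7,9,13-trien-1-yl]oxolan-2-yl}butyl]oxy}diphenylsilane | C=CCC/C=C/C=C\CCCCCC[C@@H]1CC[C@@H]([C@@H](OOC(C)(C)OC)CCCO[Si](c2ccccc2)(c2ccccc2)C(C)(C)C)O1 | intermediate
26 | (4S)-4-[(2-methoxypropan-2-yl)peroxy]-4-{(2S,5R)-5-[(7Z,9E)-tetradeca-7,9,13-trien-1-yl]oxolan-2-yl}butan-1-ol | C=CCC/C=C/C=C\CCCCCC[C@@H]1CC[C@@H]([C@@H](OOC(C)(C)OC)CCCO)O1 | intermediate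
27 | (4S)-4-[(2-methoxypropan-2-yl)peroxy]-4-{(2S,5R)-5-[(7Z,9E)-tetradeca-7,9,13-trien-1-yl]oxolan-2-yl}butanal | C=CCC/C=C/C=C\CCCCCC[C@@H]1CC[C@@H]([C@@H](OOC(C)(C)OC)CCC=O)O1 | intermediate
28 | acetyl chloride | CC(=O)Cl | starting material
29 | ketene | C=C=O | intermediate
30 | (4R)-4-[(3S)-3-[(2-methoxypropan-2-yl)peroxy]-3-{(2S,5R)-5-[(7Z,9E)-tetradeca-7,9,13-trien-1-yl]oxolan-2-yl}propyl]oxetan-2-one | C=CCC/C=C/C=C\CCCCCC[C@@H]1CC[C@@H]([C@@H](OOC(C)(C)OC)CC[C@@H]2CC(=O)O2)O1 | intermediate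
31 | (4R)-4-[(3S)-3-hydroperoxy-3-{(2S,5R)-5-[(7Z,9E)-tetradeca-7,9,13-trien-1-yl]oxolan-2-yl}propyl]oxetan-2-one | C=CCC/C=C/C=C\CCCCCC[C@@H]1CC[C@@H]([C@@H](OO)CC[C@@H]2CC(=O)O2)O1 | intermediate
32 | 2-[(3S,6S)-6-{(2S,5R)-5-[(7Z,9E)-tetradeca-7,9,13-trien-1-yl]oxolan-2-yl}-1,2-dioxan-3-yl]acetic acid | C=CCC/C=C/C=C\CCCCCC[C@@H]1CC[C@@H]([C@@H]2CC[C@@H](CC(=O)O)OO2)O1 | target

**Step count**
Total: 19 steps. Longest linear sequence: 14 steps (1, 2, 3, 7, 8, 9, 11, 12, 14, 15, 16, 17, 18, 19).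

**Steps most likely to fail**

Step 19. The peroxide anion may attack the lactone carbonyl (inter- or intramolecular acyl–oxygen cleavage), or base-induced Kornblum–DeLaMare fragmentation of the secondary hydroperoxide may outrun the SN2 at the secondary lactone carbon. The fallback sets out from 30 and comes back to the route at 32, using the known intramolecular peroxide conjugate addition. Catalytic K2CO3 in MeOH at 0 °C should open the lactone at the acyl carbon to methyl (3R,6S)-3-hydroxy-6-[(2-methoxypropan-2-yl)peroxy]-6-{(2S,5R)-5-[(7Z,9E)-tetradeca-7,9,13-trien-1-yl]oxolan-2-yl}hexanoate F1. MeSO2Cl and Et3N in CH2Cl2 should give its 3-methanesulfonate F2, which 1,8-diazabicyclo[5.4.0]undec-7-ene eliminates to the (2E)-enoate F3. AcOH/THF/H2O then frees the hydroperoxy enoate F4. Et2NH in CF3CH2OH should close it by 6-exo-trig peroxy-Michael addition to the dioxane methyl ester F5; the diequatorial trans (3S,6S) isomer is expected to predominate and is separated from its C3 epimer. LiOH in THF/H2O gives 32.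

Step 14. E2 elimination of the triflate, or ionisation assisted by the oxolane oxygen with ring expansion, may compete with direct SN2 inversion at the α-alkoxy secondary carbon. The fallback sets out from 20 and comes back at 25; it delivers the oxygen–oxygen unit as the small hydroperoxide anion to a non-ionising sulfonate and puts the ketal on afterwards. MeSO2Cl and Et3N should give the (1R)-methanesulfonate F6. KOH and 50 % aqueous H2O2 in MeOH/THF at rt should displace it with inversion to the free (4S)-hydroperoxide F7. 2-Methoxypropene with catalytic pyridinium p-toluenesulfonate in CH2Cl2 at 0 °C then gives 25.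

Step 17. Enantiofacial discrimination at C3 may be insufficient, LiClO4 may ionise the peroxyketal, or ketene dimerisation may outrun addition to the aldehyde. The fallback sets out from 27 and comes back at 30; it separates C2–C3 bond formation from lactone closure. The magnesium enolate of (S)-2-hydroxy-1,2,2-triphenylethyl acetate (LiN(i-Pr)2, then MgBr2, THF, below −100 °C) should add to 27 to give the acetate aldol ester F8 with the (3R) carbinol; the (R)-reagent is used if the sense proves opposite. KOH in MeOH/H2O releases the (3R)-3-hydroxy acid F9 and the auxiliary diol. PhSO2Cl in pyridine at 0 °C lactonises F9 by carboxyl activation with retention at C3 to give 30.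

**Further compounds**
F1 | step 19 | methyl (3R,6S)-3-hydroxy-6-[(2-methoxypropan-2-yl)peroxy]-6-{(2S,5R)-5-[(7Z,9E)-tetradeca-7,9,13-trien-1-yl]oxolan-2-yl}hexanoate | C=CCC/C=C/C=C\CCCCCC[C@@H]1CC[C@@H]([C@@H](OOC(C)(C)OC)CC[C@@H](O)CC(=O)OC)O1
F2 | step 19 | methyl (3R,6S)-3-(methanesulfonyloxy)-6-[(2-methoxypropan-2-yl)peroxy]-6-{(2S,5R)-5-[(7Z,9E)-tetradeca-7,9,13-trien-1-yl]oxolan-2-yl}hexanoate | C=CCC/C=C/C=C\CCCCCC[C@@H]1CC[C@@H]([C@@H](OOC(C)(C)OC)CC[C@@H](OS(C)(=O)=O)CC(=O)OC)O1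
F3 | step 19 | methyl (2E,6S)-6-[(2-methoxypropan-2-yl)peroxy]-6-{(2S,5R)-5-[(7Z,9E)-tetradeca-7,9,13-trien-1-yl]oxolan-2-yl}hex-2-enoate | C=CCC/C=C/C=C\CCCCCC[C@@H]1CC[C@@H]([C@@H](OOC(C)(C)OC)CC/C=C/C(=O)OC)O1
F4 | step 19 | methyl (2E,6S)-6-hydroperoxy-6-{(2S,5R)-5-[(7Z,9E)-tetradeca-7,9,13-trien-1-yl]oxolan-2-yl}hex-2-enoate | C=CCC/C=C/C=C\CCCCCC[C@@H]1CC[C@@H]([C@@H](OO)CC/C=C/C(=O)OC)O1
F5 | step 19 | methyl 2-[(3S,6S)-6-{(2S,5R)-5-[(7Z,9E)-tetradeca-7,9,13-trien-1-yl]oxolan-2-yl}-1,2-dioxan-3-yl]acetate | C=CCC/C=C/C=C\CCCCCC[C@@H]1CC[C@@H]([C@@H]2CC[C@@H](CC(=O)OC)OO2)O1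
F6 | step 14 | (1R)-4-{[tert-butyl(diphenyl)silyl]oxy}-1-{(2S,5R)-5-[(7Z,9E)-tetradeca-7,9,13-trien-1-yl]oxolan-2-yl}butyl methanesulfonate | C=CCC/C=C/C=C\CCCCCC[C@@H]1CC[C@@H]([C@H](OS(C)(=O)=O)CCCO[Si](c2ccccc2)(c2ccccc2)C(C)(C)C)O1
F7 | step 14 | tert-butyl{[(4S)-4-hydroperoxy-4-{(2S,5R)-5-[(7Z,9E)-tetradeca-7,9,13-trien-1-yl]oxolan-2-yl}butyl]oxy}diphenylsilane | C=CCC/C=C/C=C\CCCCCC[C@@H]1CC[C@@H]([C@@H](OO)CCCO[Si](c2ccccc2)(c2ccccc2)C(C)(C)C)O1
F8 | step 17 | (1S)-2-hydroxy-1,2,2-triphenylethyl (3R,6S)-3-hydroxy-6-[(2-methoxypropan-2-yl)peroxy]-6-{(2S,5R)-5-[(7Z,9E)-tetradeca-7,9,13-trien-1-yl]oxolan-2-yl}hexanoate | C=CCC/C=C/C=C\CCCCCC[C@@H]1CC[C@@H]([C@@H](OOC(C)(C)OC)CC[C@@H](O)CC(=O)O[C@@H](c2ccccc2)C(O)(c2ccccc2)c2ccccc2)O1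
F9 | step 17 | (3R,6S)-3-hydroxy-6-[(2-methoxypropan-2-yl)peroxy]-6-{(2S,5R)-5-[(7Z,9E)-tetradeca-7,9,13-trien-1-yl]oxolan-2-yl}hexanoic acid | C=CCC/C=C/C=C\CCCCCC[C@@H]1CC[C@@H]([C@@H](OOC(C)(C)OC)CC[C@@H](O)CC(=O)O)O1
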